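## Retrosynthetic overview

1. The seven-membered ring is made last, by ring-closing metathesis (C8=C9) of a cyclopentane carrying a C10 vinyl carbinol isovalerate and a C6 homoallylic alcohol; C6 aroylation and phenol unmasking follow.
2. C6–C7 bond: intermolecular, reagent-controlled carbonyl methallylation (allylboration) of the C6 aldehyde on the cyclopentane core with a 2-methylallyl unit.
3. C10 carbinol: acetylide opening of a bridged γ-lactone (C10 carbonyl to C4 oxygen), asymmetric transfer hydrogenation of the ynone, semihydrogenation.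
4. C4 tertiary C–O: iodolactonisation of a cyclopentene acid (oxygen delivered cis to C10); the cyclopentene (five-membered ring, made first) comes from ring-closing metathesis.
5. C1/C5: (5S)-menthyloxybutenolide, trans conjugate addition of the isopropylvinyl unit, then enolate methylation and allylation, each anti to the C5 substituent.

Assumption: labels C1–C10 are the daucane locants of the target (C1 quaternary ring-fusion carbon, C4 carbinol carbon with isopropyl, C5 ring-fusion CH, C6 aroyloxy carbon, C8=C9 alkene, C10 isovaleryloxy carbon); (+)-menthol and 3-methylbut-1-yne are taken as inexpensive commercial materials.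

## Route

Step 1
Reactants: 1 furfural
Product: 2 5-hydroxyfuran-2(5H)-one (racemic)
Conditions: O2, hν (visible), 5,10,15,20-tetraphenylporphyrin (cat.), MeOH/CH2Cl2, 20 °C
Reagents that add atoms: oxygen, O=O
Why: Singlet-oxygen [4+2] cycloaddition to the furan (photooxygenation) followed by methanolytic loss of the formyl carbon as methyl formate gives the γ-hydroxybutenolide, whose hemiacetal carbon is racemic and labile.

Step 2
Reactants: 2 5-hydroxyfuran-2(5H)-one; 3 (+)-menthol, (1S,2R,5S)-5-methyl-2-(propan-2-yl)cyclohexan-1-ol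
Product: 4 (5S)-5-[(1S,2R,5S)-menthyloxy]furan-2(5H)-one
Conditions: (±)-camphor-10-sulfonic acid (cat.), toluene, reflux (−H2O); crystallisation from light petroleum, mother liquor re-equilibrated with acid
Reagents that add atoms: none
Why: Acid-catalysed acetalisation gives both acetal epimers, which interconvert under acid while the (5S) epimer of the (+)-menthol series crystallises (crystallisation-induced diastereomer transformation), fixing the acetal carbon that later controls C5.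

Step 3
Reactants: 5 3-methylbut-1-yne
Product: 7 2-bromo-3-methylbut-1-ene, via alkenylborane 6 (not isolated)
Conditions: B-bromo-9-BBN, CH2Cl2, 0 °C; then AcOH, 0 → 20 °C
Reagents that add atoms: B-bromo-9-borabicyclo[3.3.1]nonane, BrB1C2CCCC1CCC2
Why: Markovnikov syn-bromoboration of the terminal alkyne (haloboration) puts bromine on the internal carbon, and protodeboronation with acetic acid gives the 2-bromo-1-alkene; no stereocentre is formed.

Step 4
Reactants: 4 (5S)-5-[(1S,2R,5S)-menthyloxy]furan-2(5H)-one; 7 2-bromo-3-methylbut-1-ene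
Product: 9 (4R,5S)-4-(3-methylbut-1-en-2-yl)-5-[(1S,2R,5S)-menthyloxy]oxolan-2-one, via alkenylmagnesium bromide 8 (not isolated)
Conditions: 7, Mg, THF, 40 °C; then CuBr·SMe2 (10 mol %), 4, THF, −78 → −40 °C; H2O work-up
Reagents that add atoms: none
Why: Copper-catalysed conjugate (Michael-type 1,4-) addition of the Grignard reagent occurs anti to the bulky menthyloxy group on the adjacent acetal carbon, setting the future C5 stereocentre (4R in the lactone) trans to it.

Step 5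
Reactants: 9 (4R,5S)-4-(3-methylbut-1-en-2-yl)-5-[(1S,2R,5S)-menthyloxy]oxolan-2-one
Product: 10 (3S,4R,5S)-3-methyl-4-(3-methylbut-1-en-2-yl)-5-[(1S,2R,5S)-menthyloxy]oxolan-2-one
Conditions: LiN(i-Pr)2, THF, −78 °C; MeI, −78 → −40 °C
Reagents that add atoms: iodomethane, IC
Why: Lactone enolate alkylation places methyl anti to the neighbouring alkenyl group (3,4-trans), a centre that is re-enolised in the next step so that only the presence of the methyl group matters.

Step 6
Reactants: 10 (3S,4R,5S)-3-methyl-4-(3-methylbut-1-en-2-yl)-5-[(1S,2R,5S)-menthyloxy]oxolan-2-one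
Product: 11 (3S,4S,5S)-3-methyl-4-(3-methylbut-1-en-2-yl)-5-[(1S,2R,5S)-menthyloxy]-3-(prop-2-en-1-yl)oxolan-2-one
Conditions: LiN(i-Pr)2, THF/DMPU, −78 °C; allyl bromide, −78 → −20 °C
Reagents that add atoms: allyl bromide, C=CCBr
Why: Diastereoselective alkylation of the tetrasubstituted lactone enolate again occurs anti to the adjacent alkenyl group, so allyl ends up trans and methyl cis to it, creating the quaternary future C1 centre (the C4 label changes from R to S only through a priority change).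

Step 7
Reactants: 11 (3S,4S,5S)-3-methyl-4-(3-methylbut-1-en-2-yl)-5-[(1S,2R,5S)-menthyloxy]-3-(prop-2-en-1-yl)oxolan-2-one
Product: 12 (2S,3S)-3-(hydroxymethyl)-2,5-dimethyl-4-methylidene-2-(prop-2-en-1-yl)hexan-1-ol
Conditions: LiAlH4, THF, 0 → 20 °C; H2O work-up
Reagents that add atoms: none
Why: Hydride reduction of the lactone carbonyl and of the aldehyde released from the acyl acetal gives the 1,4-diol and returns the auxiliary without touching either stereocentre, fast reduction preventing epimerisation of the transient aldehyde.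

Step 8
Reactants: 12 (2S,3S)-3-(hydroxymethyl)-2,5-dimethyl-4-methylidene-2-(prop-2-en-1-yl)hexan-1-ol
Product: 13 (2S,3S)-3-{[(tert-butyldiphenylsilyl)oxy]methyl}-2,5-dimethyl-4-methylidene-2-(prop-2-en-1-yl)hexan-1-ol
Conditions: t-BuPh2SiCl (1.0 equiv), imidazole, CH2Cl2, −20 °C
Reagents that add atoms: tert-butyl(chloro)diphenylsilane, CC(C)(C)[Si](Cl)(c1ccccc1)c1ccccc1
Why: Silylation with the bulky chlorosilane differentiates the two primary alcohols sterically, reacting at the C6 hydroxymethyl on the CH carbon in preference to the neopentyl C10 hydroxymethyl on the quaternary carbon.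

Step 9
Reactants: 13 (2S,3S)-3-{[(tert-butyldiphenylsilyl)oxy]methyl}-2,5-dimethyl-4-methylidene-2-(prop-2-en-1-yl)hexan-1-ol
Product: 14 (2S,3S)-3-{[(tert-butyldiphenylsilyl)oxy]methyl}-2,5-dimethyl-4-methylidene-2-(prop-2-en-1-yl)hexanal
Conditions: Dess–Martin periodinane, CH2Cl2, 20 °C
Reagents that add atoms: none
Why: Dess–Martin oxidation converts the neopentyl primary alcohol into a non-enolisable aldehyde without touching the alkenes or the silyl ether.

Step 10
Reactants: 14 (2S,3S)-3-{[(tert-butyldiphenylsilyl)oxy]methyl}-2,5-dimethyl-4-methylidene-2-(prop-2-en-1-yl)hexanal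
Product: 15 (2S,3S)-3-{[(tert-butyldiphenylsilyl)oxy]methyl}-2,5-dimethyl-4-methylidene-2-(prop-2-en-1-yl)hexanoic acid
Conditions: NaClO2, NaH2PO4, 2-methylbut-2-ene, t-BuOH/H2O, 20 °C
Reagents that add atoms: sodium chlorite, [Na+].[O-]Cl=O
Why: Pinnick oxidation takes the aldehyde to the acid while 2-methylbut-2-ene scavenges the hypochlorous acid by-product and so protects both alkenes.

Step 11
Reactants: 15 (2S,3S)-3-{[(tert-butyldiphenylsilyl)oxy]methyl}-2,5-dimethyl-4-methylidene-2-(prop-2-en-1-yl)hexanoic acid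
Product: 16 (1S,2S)-2-{[(tert-butyldiphenylsilyl)oxy]methyl}-1-methyl-3-(propan-2-yl)cyclopent-3-ene-1-carboxylic acid
Conditions: second-generation Grubbs catalyst (5 mol %), CH2Cl2 (5 mM), 40 °C
Reagents that add atoms: none
Why: Ring-closing metathesis between the allyl group and the 1,1-disubstituted alkene, helped by the quaternary centre and driven by loss of ethene, forms the trisubstituted cyclopentene (C3=C4) with both stereocentres untouched.

Step 12
Reactants: 16 (1S,2S)-2-{[(tert-butyldiphenylsilyl)oxy]methyl}-1-methyl-3-(propan-2-yl)cyclopent-3-ene-1-carboxylic acid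
Product: 17 (1S,4S,6S,7S)-7-{[(tert-butyldiphenylsilyl)oxy]methyl}-6-iodo-4-methyl-1-(propan-2-yl)-2-oxabicyclo[2.2.1]heptan-3-one
Conditions: I2, NaHCO3, MeCN, 0 °C, dark
Reagents that add atoms: iodine, [I][I]
Why: In this iodolactonisation the carboxylate can only reach the alkene face cis to itself and attacks the more substituted (Markovnikov) carbon of the iodonium ion, so the tertiary C4–O bond forms cis to C10 (the target configuration) with iodine anti at C3.

Step 13
Reactants: 17 (1S,4S,6S,7S)-7-{[(tert-butyldiphenylsilyl)oxy]methyl}-6-iodo-4-methyl-1-(propan-2-yl)-2-oxabicyclo[2.2.1]heptan-3-one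
Product: 18 (1S,4S,7S)-7-{[(tert-butyldiphenylsilyl)oxy]methyl}-4-methyl-1-(propan-2-yl)-2-oxabicyclo[2.2.1]heptan-3-one
Conditions: Bu3SnH, AIBN (cat.), toluene, 80 °C
Reagents that add atoms: none
Why: Radical chain dehalogenation removes the secondary iodide without affecting the lactone, the silyl ether or any stereocentre.

Step 14
Reactants: 18 (1S,4S,7S)-7-{[(tert-butyldiphenylsilyl)oxy]methyl}-4-methyl-1-(propan-2-yl)-2-oxabicyclo[2.2.1]heptan-3-one
Product: 19 1-[(1S,2S,3S)-2-{[(tert-butyldiphenylsilyl)oxy]methyl}-3-hydroxy-1-methyl-3-(propan-2-yl)cyclopentyl]-3-(trimethylsilyl)prop-2-yn-1-one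
Conditions: Me3SiC≡CH, n-BuLi, THF, −78 °C; then 18, −78 °C; H2O work-up
Reagents that add atoms: ethynyltrimethylsilane, C#C[Si](C)(C)C
Why: Nucleophilic acyl substitution of the strained bridged lactone by the lithium acetylide stops at the hindered neopentyl-type ynone and releases the tertiary C4 alcohol with its configuration intact.

Step 15
Reactants: 19 1-[(1S,2S,3S)-2-{[(tert-butyldiphenylsilyl)oxy]methyl}-3-hydroxy-1-methyl-3-(propan-2-yl)cyclopentyl]-3-(trimethylsilyl)prop-2-yn-1-one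
Product: 20 (1S)-1-[(1S,2S,3S)-2-{[(tert-butyldiphenylsilyl)oxy]methyl}-3-hydroxy-1-methyl-3-(propan-2-yl)cyclopentyl]-3-(trimethylsilyl)prop-2-yn-1-ol
Conditions: Ru[(S,S)-TsDPEN](p-cymene) (2 mol %), i-PrOH, 25 °C
Reagents that add atoms: none
Why: Noyori asymmetric transfer hydrogenation of the acetylenic ketone is catalyst-controlled, the (S,S)-ligand giving the (S)-propargylic alcohol, which is the C10 configuration of the target.

Step 16
Reactants: 20 (1S)-1-[(1S,2S,3S)-2-{[(tert-butyldiphenylsilyl)oxy]methyl}-3-hydroxy-1-methyl-3-(propan-2-yl)cyclopentyl]-3-(trimethylsilyl)prop-2-yn-1-ol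
Product: 21 (1S)-1-[(1S,2S,3S)-2-{[(tert-butyldiphenylsilyl)oxy]methyl}-3-hydroxy-1-methyl-3-(propan-2-yl)cyclopentyl]-3-(trimethylsilyl)prop-2-yn-1-yl 3-methylbutanoate
Conditions: 3-methylbutanoyl chloride, pyridine, DMAP (cat.), CH2Cl2, 0 → 20 °C
Reagents that add atoms: 3-methylbutanoyl chloride, CC(C)CC(=O)Cl
Why: DMAP-catalysed acylation esterifies the only secondary alcohol, the tertiary C4 alcohol being too hindered to react.

Step 17
Reactants: 21 (1S)-1-[(1S,2S,3S)-2-{[(tert-butyldiphenylsilyl)oxy]methyl}-3-hydroxy-1-methyl-3-(propan-2-yl)cyclopentyl]-3-(trimethylsilyl)prop-2-yn-1-yl 3-methylbutanoate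
Product: 22 (1R)-1-[(1S,2S,3S)-3-hydroxy-2-(hydroxymethyl)-1-methyl-3-(propan-2-yl)cyclopentyl]prop-2-yn-1-yl 3-methylbutanoate
Conditions: Bu4NF, AcOH, THF, 0 → 20 °C
Reagents that add atoms: none
Why: Fluoride-mediated desilylation cleaves both the O–Si bond of the silyl ether and the C–Si bond of the alkynylsilane while the acetic acid buffer protects the ester (the C10 label changes from S to R only because silicon is lost).

Step 18
Reactants: 22 (1R)-1-[(1S,2S,3S)-3-hydroxy-2-(hydroxymethyl)-1-methyl-3-(propan-2-yl)cyclopentyl]prop-2-yn-1-yl 3-methylbutanoate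
Product: 23 (1R)-1-[(1S,2S,3S)-3-hydroxy-2-(hydroxymethyl)-1-methyl-3-(propan-2-yl)cyclopentyl]prop-2-en-1-yl 3-methylbutanoate
Conditions: H2 (1 atm), Pd/CaCO3 poisoned with Pb(OAc)2, quinoline, EtOAc, 20 °C
Reagents that add atoms: none
Why: Lindlar semihydrogenation stops at the terminal alkene because the poisoned palladium surface does not reduce alkenes.

Step 19
Reactants: 23 (1R)-1-[(1S,2S,3S)-3-hydroxy-2-(hydroxymethyl)-1-methyl-3-(propan-2-yl)cyclopentyl]prop-2-en-1-yl 3-methylbutanoate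
Product: 24 (1R)-1-[(1S,2R,3S)-2-formyl-3-hydroxy-1-methyl-3-(propan-2-yl)cyclopentyl]prop-2-en-1-yl 3-methylbutanoate
Conditions: Dess–Martin periodinane, NaHCO3, CH2Cl2, 0 °C
Reagents that add atoms: none
Why: Buffered Dess–Martin oxidation of the only oxidisable (primary) alcohol gives the aldehyde under non-basic conditions that neither epimerise C5 nor trigger retro-aldol or dehydration of the β-hydroxy aldehyde (the ring CH label becomes 2R by priority change only).

Step 20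
Reactants: 24 (1R)-1-[(1S,2R,3S)-2-formyl-3-hydroxy-1-methyl-3-(propan-2-yl)cyclopentyl]prop-2-en-1-yl 3-methylbutanoate
Product: 25 (1R)-1-[(1S,2S,3S)-3-hydroxy-2-[(1R)-1-hydroxy-3-methylbut-3-en-1-yl]-1-methyl-3-(propan-2-yl)cyclopentyl]prop-2-en-1-yl 3-methylbutanoate
Conditions: (+)-Ipc2BOMe, 2-methylallylmagnesium chloride, Et2O, −78 → 20 °C; then 24, −78 °C; then H2O2, pH 7 buffer, 0 °C
Reagents that add atoms: 2-methylallylmagnesium chloride, CC(=C)C[Mg]Cl
Why: In this Brown allylboration, an intermolecular carbonyl allylation that joins the cyclopentane fragment to the C7–C8 unit, the methallylborane adds through a closed chair transition state and the isopinocampheyl groups derived from (−)-α-pinene direct attack to the Re face of the aldehyde, setting C6 as R under reagent control.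

Step 21
Reactants: 25 (1R)-1-[(1S,2S,3S)-3-hydroxy-2-[(1R)-1-hydroxy-3-methylbut-3-en-1-yl]-1-methyl-3-(propan-2-yl)cyclopentyl]prop-2-en-1-yl 3-methylbutanoate
Product: 26 (3S,3aS,4R,8R,8aS)-3,4-dihydroxy-6,8a-dimethyl-3-(propan-2-yl)-1,2,3,3a,4,5,8,8a-octahydroazulen-8-yl 3-methylbutanoate
Conditions: second-generation Hoveyda–Grubbs catalyst (10 mol %), toluene (2 mM), 80 °C
Reagents that add atoms: none
Why: Ring-closing metathesis of the vinyl and 2-methylallyl groups held trans on the cyclopentane closes the seven-membered ring with the trisubstituted C8=C9 alkene, ethene loss driving the reaction and no stereocentre being touched.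

Step 22
Reactants: 26 (3S,3aS,4R,8R,8aS)-3,4-dihydroxy-6,8a-dimethyl-3-(propan-2-yl)-1,2,3,3a,4,5,8,8a-octahydroazulen-8-yl 3-methylbutanoate
Product: 27 (3S,3aS,4R,8R,8aS)-3-hydroxy-6,8a-dimethyl-8-[(3-methylbutanoyl)oxy]-3-(propan-2-yl)-1,2,3,3a,4,5,8,8a-octahydroazulen-4-yl 4-(acetyloxy)benzoate
Conditions: 4-acetoxybenzoyl chloride, Et3N, DMAP, CH2Cl2, 0 → 20 °C
Reagents that add atoms: 4-acetoxybenzoyl chloride, CC(=O)Oc1ccc(cc1)C(Cl)=O
Why: DMAP-catalysed acylation with the acid chloride esterifies the single secondary alcohol at C6 with retention, the tertiary C4 alcohol being inert.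

Step 23
Reactants: 27 (3S,3aS,4R,8R,8aS)-3-hydroxy-6,8a-dimethyl-8-[(3-methylbutanoyl)oxy]-3-(propan-2-yl)-1,2,3,3a,4,5,8,8a-octahydroazulen-4-yl 4-(acetyloxy)benzoate
Product: 28 (3S,3aS,4R,8R,8aS)-3-hydroxy-6,8a-dimethyl-8-[(3-methylbutanoyl)oxy]-3-(propan-2-yl)-1,2,3,3a,4,5,8,8a-octahydroazulen-4-yl 4-hydroxybenzoate (target)
Conditions: K2CO3 (cat.), MeOH, 0 °C
Reagents that add atoms: none
Why: Base-catalysed transesterification (methanolysis) cleaves the aryl acetate, which is far more reactive than the hindered alkyl isovalerate and the benzoate (deactivated once the phenoxide forms), and liberates the target.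

## Compound list

1 | furfural (furan-2-carbaldehyde) | O=Cc1ccco1 | starting material
2 | 5-hydroxyfuran-2(5H)-one (racemic) | O=C1C=CC(O)O1 | intermediate
3 | (+)-menthol, (1S,2R,5S)-5-methyl-2-(propan-2-yl)cyclohexan-1-ol | O[C@H]1C[C@@H](C)CC[C@@H]1C(C)C | starting material
4 | (5S)-5-[(1S,2R,5S)-menthyloxy]furan-2(5H)-one | O=C1C=C[C@@H](O[C@H]2C[C@@H](C)CC[C@@H]2C(C)C)O1 | intermediate
5 | 3-methylbut-1-yne | CC(C)C#C | starting material
6 | 9-[(Z)-2-bromo-3-methylbut-1-en-1-yl]-9-borabicyclo[3.3.1]nonane | Br/C(C(C)C)=C\B1C2CCCC1CCC2 | intermediate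
7 | 2-bromo-3-methylbut-1-ene | CC(C)C(Br)=C | intermediate
8 | (3-methylbut-1-en-2-yl)magnesium bromide | CC(C)C(=C)[Mg]Br | intermediate
9 | (4R,5S)-4-(3-methylbut-1-en-2-yl)-5-[(1S,2R,5S)-menthyloxy]oxolan-2-one (alkenyl trans to menthyloxy) | O=C1C[C@@H]([C@@H](O[C@H]2C[C@@H](C)CC[C@@H]2C(C)C)O1)C(=C)C(C)C | intermediate
10 | (3S,4R,5S)-3-methyl-4-(3-methylbut-1-en-2-yl)-5-[(1S,2R,5S)-menthyloxy]oxolan-2-one (methyl trans to alkenyl) | O=C1[C@@H](C)[C@@H]([C@@H](O[C@H]2C[C@@H](C)CC[C@@H]2C(C)C)O1)C(=C)C(C)C | intermediate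
11 | (3S,4S,5S)-3-methyl-4-(3-methylbut-1-en-2-yl)-5-[(1S,2R,5S)-menthyloxy]-3-(prop-2-en-1-yl)oxolan-2-one (allyl trans to alkenyl) | O=C1[C@@]([C@@H]([C@@H](O[C@H]2C[C@@H](C)CC[C@@H]2C(C)C)O1)C(=C)C(C)C)(C)CC=C | intermediate
12 | (2S,3S)-3-(hydroxymethyl)-2,5-dimethyl-4-methylidene-2-(prop-2-en-1-yl)hexan-1-ol | OC[C@@]([C@@H](CO)C(=C)C(C)C)(C)CC=C | intermediate
13 | (2S,3S)-3-{[(tert-butyldiphenylsilyl)oxy]methyl}-2,5-dimethyl-4-methylidene-2-(prop-2-en-1-yl)hexan-1-ol | OC[C@@]([C@@H](CO[Si](c1ccccc1)(c1ccccc1)C(C)(C)C)C(=C)C(C)C)(C)CC=C | intermediate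
14 | (2S,3S)-3-{[(tert-butyldiphenylsilyl)oxy]methyl}-2,5-dimethyl-4-methylidene-2-(prop-2-en-1-yl)hexanal | O=C[C@@]([C@@H](CO[Si](c1ccccc1)(c1ccccc1)C(C)(C)C)C(=C)C(C)C)(C)CC=C | intermediate
15 | (2S,3S)-3-{[(tert-butyldiphenylsilyl)oxy]methyl}-2,5-dimethyl-4-methylidene-2-(prop-2-en-1-yl)hexanoic acid | OC(=O)[C@@]([C@@H](CO[Si](c1ccccc1)(c1ccccc1)C(C)(C)C)C(=C)C(C)C)(C)CC=C | intermediate
16 | (1S,2S)-2-{[(tert-butyldiphenylsilyl)oxy]methyl}-1-methyl-3-(propan-2-yl)cyclopent-3-ene-1-carboxylic acid | OC(=O)[C@@]1(C)CC=C(C(C)C)[C@@H]1CO[Si](c1ccccc1)(c1ccccc1)C(C)(C)C | intermediate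
17 | (1S,4S,6S,7S)-7-{[(tert-butyldiphenylsilyl)oxy]methyl}-6-iodo-4-methyl-1-(propan-2-yl)-2-oxabicyclo[2.2.1]heptan-3-one | O=C1[C@@]2(C)C[C@H](I)[C@](O1)(C(C)C)[C@@H]2CO[Si](c1ccccc1)(c1ccccc1)C(C)(C)C | intermediate
18 | (1S,4S,7S)-7-{[(tert-butyldiphenylsilyl)oxy]methyl}-4-methyl-1-(propan-2-yl)-2-oxabicyclo[2.2.1]heptan-3-one | O=C1[C@@]2(C)CC[C@](O1)(C(C)C)[C@@H]2CO[Si](c1ccccc1)(c1ccccc1)C(C)(C)C | intermediate
19 | 1-[(1S,2S,3S)-2-{[(tert-butyldiphenylsilyl)oxy]methyl}-3-hydroxy-1-methyl-3-(propan-2-yl)cyclopentyl]-3-(trimethylsilyl)prop-2-yn-1-one | C[Si](C)(C)C#CC(=O)[C@@]1(C)CC[C@](O)(C(C)C)[C@@H]1CO[Si](c1ccccc1)(c1ccccc1)C(C)(C)C | intermediate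
20 | (1S)-1-[(1S,2S,3S)-2-{[(tert-butyldiphenylsilyl)oxy]methyl}-3-hydroxy-1-methyl-3-(propan-2-yl)cyclopentyl]-3-(trimethylsilyl)prop-2-yn-1-ol | C[Si](C)(C)C#C[C@@H](O)[C@@]1(C)CC[C@](O)(C(C)C)[C@@H]1CO[Si](c1ccccc1)(c1ccccc1)C(C)(C)C | intermediate
21 | (1S)-1-[(1S,2S,3S)-2-{[(tert-butyldiphenylsilyl)oxy]methyl}-3-hydroxy-1-methyl-3-(propan-2-yl)cyclopentyl]-3-(trimethylsilyl)prop-2-yn-1-yl 3-methylbutanoate | C[Si](C)(C)C#C[C@@H](OC(=O)CC(C)C)[C@@]1(C)CC[C@](O)(C(C)C)[C@@H]1CO[Si](c1ccccc1)(c1ccccc1)C(C)(C)C | intermediate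
22 | (1R)-1-[(1S,2S,3S)-3-hydroxy-2-(hydroxymethyl)-1-methyl-3-(propan-2-yl)cyclopentyl]prop-2-yn-1-yl 3-methylbutanoate | C#C[C@@H](OC(=O)CC(C)C)[C@@]1(C)CC[C@](O)(C(C)C)[C@@H]1CO | intermediate
23 | (1R)-1-[(1S,2S,3S)-3-hydroxy-2-(hydroxymethyl)-1-methyl-3-(propan-2-yl)cyclopentyl]prop-2-en-1-yl 3-methylbutanoate | C=C[C@@H](OC(=O)CC(C)C)[C@@]1(C)CC[C@](O)(C(C)C)[C@@H]1CO | intermediate
24 | (1R)-1-[(1S,2R,3S)-2-formyl-3-hydroxy-1-methyl-3-(propan-2-yl)cyclopentyl]prop-2-en-1-yl 3-methylbutanoate | C=C[C@@H](OC(=O)CC(C)C)[C@@]1(C)CC[C@](O)(C(C)C)[C@@H]1C=O | intermediate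
25 | (1R)-1-[(1S,2S,3S)-3-hydroxy-2-[(1R)-1-hydroxy-3-methylbut-3-en-1-yl]-1-methyl-3-(propan-2-yl)cyclopentyl]prop-2-en-1-yl 3-methylbutanoate | C=C[C@@H](OC(=O)CC(C)C)[C@@]1(C)CC[C@](O)(C(C)C)[C@@H]1[C@H](O)CC(C)=C | intermediate
26 | (3S,3aS,4R,8R,8aS)-3,4-dihydroxy-6,8a-dimethyl-3-(propan-2-yl)-1,2,3,3a,4,5,8,8a-octahydroazulen-8-yl 3-methylbutanoate | CC1=C[C@@H](OC(=O)CC(C)C)[C@@]2(C)CC[C@](O)(C(C)C)[C@@H]2[C@H](O)C1 | intermediate
27 | (3S,3aS,4R,8R,8aS)-3-hydroxy-6,8a-dimethyl-8-[(3-methylbutanoyl)oxy]-3-(propan-2-yl)-1,2,3,3a,4,5,8,8a-octahydroazulen-4-yl 4-(acetyloxy)benzoate | CC1=C[C@@H](OC(=O)CC(C)C)[C@@]2(C)CC[C@](O)(C(C)C)[C@@H]2[C@H](OC(=O)c2ccc(OC(C)=O)cc2)C1 | intermediate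
28 | (3S,3aS,4R,8R,8aS)-3-hydroxy-6,8a-dimethyl-8-[(3-methylbutanoyl)oxy]-3-(propan-2-yl)-1,2,3,3a,4,5,8,8a-octahydroazulen-4-yl 4-hydroxybenzoate | CC1=C[C@@H](OC(=O)CC(C)C)[C@@]2(C)CC[C@](O)(C(C)C)[C@@H]2[C@H](OC(=O)c2ccc(O)cc2)C1 | target

## Step count and risks

Total step count: 23. Longest linear sequence: 22 steps (steps 1, 2 and 4–23; step 3 is the side branch to bromide 7).

Three steps most likely to fail:

Step 11 (cyclopentene ring-closing metathesis). The 1,1-disubstituted alkene carries an isopropyl group and sits next to a tertiary carbon, so the metathesis may stall. The fallback sets out from 15 and comes back at 16. Acid 15 is esterified (Me3SiCHN2, MeOH/toluene) to methyl (2S,3S)-3-{[(tert-butyldiphenylsilyl)oxy]methyl}-2,5-dimethyl-4-methylidene-2-(prop-2-en-1-yl)hexanoate F1. Both alkenes are ozonised (O3, CH2Cl2/MeOH, −78 °C; Me2S) to methyl (2S,3S)-3-{[(tert-butyldiphenylsilyl)oxy]methyl}-2,5-dimethyl-4-oxo-2-(2-oxoethyl)hexanoate F2. The C3=C4 bond is then closed by an intramolecular McMurry coupling (TiCl3, Zn–Cu, DME, reflux) to methyl (1S,2S)-2-{[(tert-butyldiphenylsilyl)oxy]methyl}-1-methyl-3-(propan-2-yl)cyclopent-3-ene-1-carboxylate F3, and the ester is cleaved (Me3SiOK, THF, then mild acid) to give 16.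

Step 14 (acetylide opening of the bridged lactone). The hindered lactone may give a persistent hemiketal or suffer a second addition. The fallback sets out from 18 and comes back at 19. Lactone 18 is opened with MeNH(OMe)·HCl and i-PrMgCl (THF, −20 °C) to (1S,2S,3S)-2-{[(tert-butyldiphenylsilyl)oxy]methyl}-3-hydroxy-N-methoxy-N,1-dimethyl-3-(propan-2-yl)cyclopentane-1-carboxamide F4. This is treated with Me3SiC≡CLi (3 equiv, THF, −78 → 0 °C); the chelated adduct releases ynone 19 only on work-up.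

Step 20 (allylboration). The aldehyde is flanked by two fully substituted carbons and carries a free β-hydroxyl, so it may react slowly or with mismatched selectivity. The fallback sets out from 24 and comes back at 25. 2-Methylallylmagnesium chloride (THF, −78 °C) is added without stereocontrol, giving 25 together with its C6 epimer (1R)-1-[(1S,2S,3S)-3-hydroxy-2-[(1S)-1-hydroxy-3-methylbut-3-en-1-yl]-1-methyl-3-(propan-2-yl)cyclopentyl]prop-2-en-1-yl 3-methylbutanoate F5. The mixture is oxidised (Dess–Martin periodinane, NaHCO3, CH2Cl2, 0 °C) to (1R)-1-[(1S,2R,3S)-3-hydroxy-1-methyl-2-(3-methylbut-3-enoyl)-3-(propan-2-yl)cyclopentyl]prop-2-en-1-yl 3-methylbutanoate F6. This ketone is reduced with the (S)-2-methyl-CBS-oxazaborolidine and catecholborane (toluene, −78 °C), which distinguishes the bulky ring side from the CH2 side and returns 25.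

Further compounds
F1 | step 11 | methyl (2S,3S)-3-{[(tert-butyldiphenylsilyl)oxy]methyl}-2,5-dimethyl-4-methylidene-2-(prop-2-en-1-yl)hexanoate | COC(=O)[C@@]([C@@H](CO[Si](c1ccccc1)(c1ccccc1)C(C)(C)C)C(=C)C(C)C)(C)CC=C
F2 | step 11 | methyl (2S,3S)-3-{[(tert-butyldiphenylsilyl)oxy]methyl}-2,5-dimethyl-4-oxo-2-(2-oxoethyl)hexanoate | COC(=O)[C@@]([C@@H](CO[Si](c1ccccc1)(c1ccccc1)C(C)(C)C)C(=O)C(C)C)(C)CC=O
F3 | step 11 | methyl (1S,2S)-2-{[(tert-butyldiphenylsilyl)oxy]methyl}-1-methyl-3-(propan-2-yl)cyclopent-3-ene-1-carboxylate | COC(=O)[C@@]1(C)CC=C(C(C)C)[C@@H]1CO[Si](c1ccccc1)(c1ccccc1)C(C)(C)C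
F4 | step 14 | (1S,2S,3S)-2-{[(tert-butyldiphenylsilyl)oxy]methyl}-3-hydroxy-N-methoxy-N,1-dimethyl-3-(propan-2-yl)cyclopentane-1-carboxamide | CON(C)C(=O)[C@@]1(C)CC[C@](O)(C(C)C)[C@@H]1CO[Si](c1ccccc1)(c1ccccc1)C(C)(C)C
F5 | step 20 | (1R)-1-[(1S,2S,3S)-3-hydroxy-2-[(1S)-1-hydroxy-3-methylbut-3-en-1-yl]-1-methyl-3-(propan-2-yl)cyclopentyl]prop-2-en-1-yl 3-methylbutanoate | C=C[C@@H](OC(=O)CC(C)C)[C@@]1(C)CC[C@](O)(C(C)C)[C@@H]1[C@@H](O)CC(C)=C
F6 | step 20 | (1R)-1-[(1S,2R,3S)-3-hydroxy-1-methyl-2-(3-methylbut-3-enoyl)-3-(propan-2-yl)cyclopentyl]prop-2-en-1-yl 3-methylbutanoate | C=C[C@@H](OC(=O)CC(C)C)[C@@]1(C)CC[C@](O)(C(C)C)[C@@H]1C(=O)CC(C)=C
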